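**Assumptions (one line each):** 5‑Methoxyresorcinol (1) and (+)‑catechin (6) are purchased. The photochemical coupling gives C8‑ and C6‑benzylated catechins in about 2–3:1, and the C8 isomer is separated by preparative HPLC.

## Retrosynthetic overview
1. Pilosanol N is a C8‑CH2‑aryl catechin. Disconnecting the diarylmethane C8–CH2 bond gives (+)‑catechin (6), which already carries the 2R,3S centres, and an o‑quinone methide (o‑QM). The o‑QM comes from photodehydration of benzylic alcohol 5.
2. Alcohol 5 comes from hydroxymethylation of acetophenone 4, whose only free ring carbon lies between the two OH groups.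
3. Acetophenone 4 comes from Friedel–Crafts acetylation of 3. The ring methyl of 3 comes from reduction of the CHO group of 2, which comes from Vilsmeier formylation of 5‑methoxyresorcinol (1).
4. No ring is constructed. The chromane arrives intact in catechin. The phloroglucinol substituents are installed in the order Me, then Ac, then CH2OH, then the bridge bond.

## Forward route

**Step 1**
Reactants: 1, 5‑methoxyresorcinol (3,5‑dihydroxyanisole)
Product: 2, 2,4‑dihydroxy‑6‑methoxybenzaldehyde
Conditions: POCl3, DMF, MeCN, 0 °C → rt, 3 h; then aq. NaOAc, rt
Reagents that add atoms: DMF, CN(C)C=O (supplies the formyl carbon)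
Why: Vilsmeier formylation goes at the position ortho to OH/OMe and para to OH, which is the resorcinol "4‑type" carbon. The position between the two OH groups is hindered and is not attacked, and the aldehyde deactivates the ring against a second formylation.

**Step 2**
Reactants: 2
Product: 3, 5‑methoxy‑4‑methylbenzene‑1,3‑diol
Conditions: NaBH4 (4 equiv), EtOH, 78 °C, 6 h; then 1 M HCl
Reagents that add atoms: none (hydride only)
Why: NaBH4 reduces the aldehyde to the o‑hydroxybenzyl alkoxide. In this electron‑rich phenolate, hydroxide is lost to form an o‑QM, and conjugate hydride addition to the o‑QM gives the aryl CH3 (reductive deoxygenation of hydroxybenzaldehydes). No stereocentre is involved.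

**Step 3**
Reactants: 3
Product: 4, 1‑(4,6‑dihydroxy‑2‑methoxy‑3‑methylphenyl)ethan‑1‑one
Conditions: AcOH (3 equiv), BF3·OEt2 (5 equiv), 85 °C, 2 h; then aq. NaOAc
Reagents that add atoms: acetic acid, CC(=O)O (supplies the acetyl group)
Why: Friedel–Crafts acylation of resorcinols occurs at the carbon ortho to one OH and para to the other, giving the chelated o‑hydroxyaryl ketone. It does not occur at the carbon between the two OH groups, so Ac goes on the carbon flanked by OMe and OH.

**Step 4**
Reactants: 4
Product: 5, 1‑[2,4‑dihydroxy‑3‑(hydroxymethyl)‑6‑methoxy‑5‑methylphenyl]ethan‑1‑one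
Conditions: 37% aq. HCHO (1.3 equiv), NaOH (2 equiv), H2O, 5 °C → rt, 12 h; acidify to pH 5 with AcOH at 0 °C and extract
Reagents that add atoms: formaldehyde, C=O (supplies the CH2OH carbon)
Why: Base‑mediated hydroxymethylation of the phenolate (Lederer–Manasse type) can only occur at the single free, doubly ortho‑activated carbon, so regiochemistry is fixed. The acetyl group makes the ring less prone to self‑condensation.

**Step 5**
Reactants: 5, benzylic alcohol; 6, (+)‑catechin, (2R,3S)‑2‑(3,4‑dihydroxyphenyl)chroman‑3,5,7‑triol (3 equiv)
Product: 7, Pilosanol N
Conditions: MeCN/H2O 1:1 (5 mM in 5), pH 6 phosphate buffer, Ar‑degassed, hν 350 nm (Rayonet), 15 °C, 3 h; prep‑HPLC to separate the C8 isomer from the C6 isomer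
Reagents that add atoms: none (the aryl component is reactant 6)
Why: Proposed new method: excited 5 undergoes phenol‑to‑benzylic‑OH proton transfer and loses water to give the o‑QM (closest known reaction: Wan‑type photodehydration of o‑hydroxybenzyl alcohols). The o‑QM is then intercepted by C8 of unprotected catechin in a Michael/Friedel–Crafts‑type addition, followed by tautomerisation to the diarylmethane. Two points make the design work:
- Water adds back to the o‑QM to regenerate 5, whereas C–C bond formation is irreversible, so material funnels to product.
- At 350 nm only the acylphloroglucinol absorbs, not catechin.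

The catechin C2 and C3 centres are not involved. Neutral, 15 °C conditions avoid base‑ or heat‑induced C2 epimerisation, so 2R,3S is retained.

## Compound list
1 | 5‑methoxyresorcinol | COc1cc(O)cc(O)c1 | starting material
2 | 2,4‑dihydroxy‑6‑methoxybenzaldehyde | COc1cc(O)cc(O)c1C=O | intermediate
3 | 5‑methoxy‑4‑methylbenzene‑1,3‑diol | COc1c(C)c(O)cc(O)c1 | intermediate
4 | 1‑(4,6‑dihydroxy‑2‑methoxy‑3‑methylphenyl)ethanone | COc1c(C)c(O)cc(O)c1C(C)=O | intermediate
5 | 1‑[2,4‑dihydroxy‑3‑(hydroxymethyl)‑6‑methoxy‑5‑methylphenyl]ethanone | COc1c(C)c(O)c(CO)c(O)c1C(C)=O | intermediate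
6 | (+)‑catechin | Oc1cc(O)c2c(c1)O[C@H](c1ccc(O)c(O)c1)[C@@H](O)C2 | starting material
7 | Pilosanol N | COc1c(C)c(O)c(Cc2c(O)cc(O)c3c2O[C@H](c2ccc(O)c(O)c2)[C@@H](O)C3)c(O)c1C(C)=O | target

## Totals
Total steps: 5. Longest linear sequence: 5 (1 → 2 → 3 → 4 → 5 → 7).

## Three steps most likely to fail
1. **Step 5 (proposed new photochemical coupling).** The acetyl‑chelated phenol may waste the excited state through rapid proton transfer to the carbonyl, giving low o‑QM yield. Poor C8/C6 selectivity is also possible.
   - Fallback (known chemistry): use a regiodefined organometallic route. Make penta‑O‑benzylcatechin and brominate selectively at C8 (NBS). Do Br–Li exchange and add to the O‑benzyl‑protected aldehyde of the acetophenone ring, which is the Step 1‑type formylation of 4 with its phenols benzylated. Then remove the diarylmethanol OH and all benzyl groups by H2, Pd(OH)2/C.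
2. **Step 4 (hydroxymethylation).** The electron‑rich benzylic alcohol may self‑condense through the o‑QM during work‑up, giving diarylmethane dimers.
   - Fallback: avoid formaldehyde and base. Formylate 4 (Vilsmeier) and reduce the aldehyde with NaBH4 at 0 °C to give 5. Use 5 immediately, or prepare the 3‑(dimethylaminomethyl) Mannich base as the o‑QM precursor.
3. **Step 3 (acetylation regiochemistry).** Some acylation at the carbon between the two OH groups would give an isomer with the wrong substitution pattern.
   - Fallback: O‑acetylate 3 (Ac2O) and then run an AlCl3 Fries rearrangement. Chelation directs the acyl group to the carbon ortho to OH and next to OMe.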